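**Plan** (chroman numbering: O1, C2 Me2, C3 OH, C4 H2, C4a, C5 OH, C6 geranyl, C7 OH, C8 benzoyl, C8a)
- Cuts, in retrosynthetic order: C8–C(=O)Ph; the two C2–CH3 bonds and the ether bond O1–C2 (back to a 3-silyloxy-dihydrocoumarin); C3–C4 together with the lactone bond O1–C2; then the benzylic C–S and C–C bonds and the aryl–geranyl bond, back to phloroglucinol.
- Enabling feature: C4 is a bare benzylic CH2 on C4a, and C4a is ortho to the oxygen-bearing C8a, so C4/C4a/C8a–O1 is a latent ortho-quinone methide. C3 bears oxygen and sits next to C2, which can be a carboxyl carbon, so C3 is the α-carbon of a glycolic acid enolate.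
- Forward: the geranylated phloroglucinol ring is built first. The pyranone ring is closed onto it in one operation (C3–C4 and O1–C2), opened by double methyl addition and re-closed at O1–C2 as the dimethylpyran ring. Benzoyl and free hydroxyls come last.
- Stereochemistry: C3 is the only stereocentre. It is set as R by catalyst control of the enolate face in the annulation, and no later step breaks a bond to C3. The 2E alkene is carried in from geranyl bromide.

Key step: step 9

Abbreviations: geranyl = (2E)-3,7-dimethylocta-2,6-dien-1-yl; MOM = methoxymethyl; TBS = tert-butyldimethylsilyl; TIPS = tri(propan-2-yl)silyl; HyperBTM = 3-isopropyl-2-phenyl-3,4-dihydro-2H-benzo[4,5]thiazolo[3,2-a]pyrimidine.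

Assumption: the isothiourea follows its usual enolate model (acyl oxygen syn to sulfur, attack anti to the C2 phenyl). On that model the (2R,3S) catalyst leads to 3R; if the sense proves opposite, the enantiomeric catalyst is used.

**Route**

Step 1
Reactants: 1 phloroglucinol
Product: 2 3,5-bis(methoxymethoxy)phenol
Conditions: MOMCl (2.0 equiv), i-Pr2NEt, DMF, 0 °C → rt
Reagents that add atoms: chloromethyl methyl ether, COCCl
Why: Base-mediated O-alkylation of the phenoxides (Williamson-type acetal formation); with two equivalents the bis-ether should be the main part of the statistical mixture and is separable from the mono- and tris-ethers by chromatography.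

Step 2
Reactants: 2 3,5-bis(methoxymethoxy)phenol
Product: 3 [3,5-bis(methoxymethoxy)phenoxy]tri(propan-2-yl)silane
Conditions: TIPSCl, imidazole, DMF, rt
Reagents that add atoms: chlorotri(propan-2-yl)silane, CC(C)[Si](Cl)(C(C)C)C(C)C
Why: Imidazole-promoted silylation of the remaining phenol; the bulky TIPS ether does not direct lithiation and shields both neighbouring ring positions in step 3.

Step 3
Reactants: 3 [3,5-bis(methoxymethoxy)phenoxy]tri(propan-2-yl)silane; 4 geranyl bromide
Product: 6 [4-geranyl-3,5-bis(methoxymethoxy)phenoxy]tri(propan-2-yl)silane, via 4-lithio silyl ether 5 (not isolated)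
Conditions: n-BuLi, THF, 0 °C; then CuBr·SMe2 (10 mol %), 4, −78 °C → rt
Reagents that add atoms: none
Why: Directed ortho-metalation occurs at the C–H flanked by the two chelating MOM ethers, and the aryllithium is allylated at the primary carbon of geranyl bromide under copper catalysis (SN2 allylic substitution) with retention of the E alkene.

Step 4
Reactants: 6 [4-geranyl-3,5-bis(methoxymethoxy)phenoxy]tri(propan-2-yl)silane
Product: 7 4-geranyl-3,5-bis(methoxymethoxy)phenol
Conditions: TBAF, THF, 0 °C
Reagents that add atoms: none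
Why: Fluoride-induced cleavage of the aryl silyl ether, driven by Si–F bond formation; MOM ethers and the diene are inert.

Step 5
Reactants: 7 4-geranyl-3,5-bis(methoxymethoxy)phenol
Product: 8 2-[(dimethylamino)methyl]-4-geranyl-3,5-bis(methoxymethoxy)phenol
Conditions: Me2NH (40% aq), CH2O (37% aq), 1.05 equiv each, EtOH, 0 °C → rt
Reagents that add atoms: dimethylamine, CNC; formaldehyde, C=O
Why: Phenolic Mannich reaction: the para position is blocked by geranyl and the two ortho positions are equivalent by symmetry, so only one regioisomer can form, and one equivalent of reagent plus hydrogen bonding in the first Mannich base should hold the reaction at mono-aminomethylation.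

Step 6
Reactants: 8 2-[(dimethylamino)methyl]-4-geranyl-3,5-bis(methoxymethoxy)phenol
Product: 10 4-geranyl-3,5-bis(methoxymethoxy)-2-{[(4-methylphenyl)sulfonyl]methyl}phenol, via trimethylammonium iodide 9 (not isolated)
Conditions: MeI, MeCN, rt; then TolSO2Na, DMF, 80 °C
Reagents that add atoms: sodium 4-methylbenzenesulfinate, Cc1ccc(cc1)S(=O)[O-].[Na+]
Why: Menshutkin quaternisation turns the amine into a leaving group, and sulfinate then replaces trimethylamine at the benzylic carbon through sulfur (elimination–conjugate addition or direct SN2), the standard conversion of phenolic Mannich bases into sulfones, under neutral conditions that spare the MOM acetals.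

Step 7
Reactants: 11 methyl glycolate
Product: 12 methyl [(tert-butyldimethylsilyl)oxy]acetate
Conditions: TBSCl, imidazole, CH2Cl2, rt
Reagents that add atoms: tert-butylchlorodimethylsilane, CC(C)(C)[Si](C)(C)Cl
Why: Silylation of a primary alcohol; TBS is chosen for the glycolate oxygen because it survives organolithium and Mitsunobu conditions and later falls off under the same mild acid as aryl MOM ethers.

Step 8
Reactants: 12 methyl [(tert-butyldimethylsilyl)oxy]acetate
Product: 13 [(tert-butyldimethylsilyl)oxy]acetic acid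
Conditions: LiOH, THF–H2O, 0 °C; then cold dilute HCl to pH 4
Reagents that add atoms: lithium hydroxide, [Li+].[OH-]
Why: Saponification of the methyl ester (acyl substitution by hydroxide) at 0 °C, which the TBS ether tolerates, followed by mild acidification.

Step 9
Reactants: 10 4-geranyl-3,5-bis(methoxymethoxy)-2-{[(4-methylphenyl)sulfonyl]methyl}phenol; 13 [(tert-butyldimethylsilyl)oxy]acetic acid
Product: 16 (3R)-3-[(tert-butyldimethylsilyl)oxy]-6-geranyl-5,7-bis(methoxymethoxy)-3,4-dihydro-2H-chromen-2-one, via pivalic mixed anhydride 14 (not isolated), via ortho-quinone methide 15 (not isolated)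
Conditions: 13, t-BuCOCl, i-Pr2NEt, CH2Cl2, 0 °C; then 10, (2R,3S)-HyperBTM (10 mol %), Cs2CO3, CH2Cl2, −20 °C → rt
Reagents that add atoms: none
Why: Proposed new method: the isothiourea is acylated by 14 at the unhindered silyloxyacetyl carbonyl and pivalate deprotonates the acyl ammonium ion to a (Z)-ammonium enolate held planar by an O···S contact, while Cs2CO3 converts 10 by loss of sulfinate into methide 15; the enolate carbon adds to the exocyclic CH2 of 15 (Michael addition that restores the aromatic ring and forms C3–C4) and the freed phenoxide attacks the acyl ammonium carbonyl to form O1–C2 and release the catalyst. The closest known reaction type is the Lewis-base-catalysed (N-heterocyclic carbene, cinchona amine or isothiourea) formal [4+2] of ortho-quinone methides with C1 enolates of activated carboxylic acid derivatives to 3,4-dihydrocoumarins; what is new is the pairing of an α-silyloxyacetyl ammonium enolate with a methide that has no substituent on its CH2. The one ring formed, the lactone, closes by 6-exo-trig acyl substitution at C2. The single new stereocentre C3 is the enolate carbon, so it is controlled by the catalyst alone: the C2 phenyl of the catalyst shields one enolate face and the (2R,3S) enantiomer is expected to deliver the methide to the face that gives 3R. The step needs enolate face selectivity and C–C bond formation ahead of O-acylation of the phenoxide; the first does not depend on the achiral CH2 terminus, and the second is favoured because the phenoxide, with MOM-oxy donors ortho and para to the benzylic carbon, should expel sulfinate quickly, while the mixed anhydride is not enolised without the catalyst, which suppresses a racemic background.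

Step 10
Reactants: 16 (3R)-3-[(tert-butyldimethylsilyl)oxy]-6-geranyl-5,7-bis(methoxymethoxy)-3,4-dihydro-2H-chromen-2-one
Product: 18 2-{(2R)-2-[(tert-butyldimethylsilyl)oxy]-3-hydroxy-3-methylbutyl}-4-geranyl-3,5-bis(methoxymethoxy)phenol, via ring-opened methyl ketone 17 (not isolated)
Conditions: MeLi (4 equiv), CeCl3 (4 equiv), THF, −78 °C; then H2O
Reagents that add atoms: methyllithium, [Li]C
Why: Double nucleophilic addition of the weakly basic organocerium reagent to the aryl lactone: the phenoxide leaves after the first addition and ketone 17 should take up the second methyl faster than it enolises, so C3 is not expected to epimerise.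

Step 11
Reactants: 18 2-{(2R)-2-[(tert-butyldimethylsilyl)oxy]-3-hydroxy-3-methylbutyl}-4-geranyl-3,5-bis(methoxymethoxy)phenol
Product: 19 tert-butyl{[(3R)-6-geranyl-5,7-bis(methoxymethoxy)-2,2-dimethyl-3,4-dihydro-2H-chromen-3-yl]oxy}dimethylsilane
Conditions: PPh3, DIAD, toluene, 0 °C → 50 °C
Reagents that add atoms: none
Why: Mitsunobu cyclodehydration: the phenol is the acidic pronucleophile and displaces the oxyphosphonium of the tertiary carbinol in a 6-exo-tet etherification under neutral conditions, a known way from phenol/tertiary-carbinol pairs to 2,2-disubstituted chromans; C2 carries two identical methyls and C3 is not involved, so no stereocentre is at stake.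

Step 12
Reactants: 19 tert-butyl{[(3R)-6-geranyl-5,7-bis(methoxymethoxy)-2,2-dimethyl-3,4-dihydro-2H-chromen-3-yl]oxy}dimethylsilane; 20 N-methoxy-N-methylbenzamide
Product: 22 {(3R)-3-[(tert-butyldimethylsilyl)oxy]-6-geranyl-5,7-bis(methoxymethoxy)-2,2-dimethyl-3,4-dihydro-2H-chromen-8-yl}(phenyl)methanone, via 8-lithiochroman 21 (not isolated)
Conditions: n-BuLi, THF, 0 °C; then 20, −78 °C → rt; H2O
Reagents that add atoms: none
Why: Directed ortho-metalation at C8, the only remaining ring C–H and flanked by the C7 MOM ether and O1, followed by acylation with the Weinreb amide, whose chelated tetrahedral adduct prevents over-addition.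

Step 13
Reactants: 22 {(3R)-3-[(tert-butyldimethylsilyl)oxy]-6-geranyl-5,7-bis(methoxymethoxy)-2,2-dimethyl-3,4-dihydro-2H-chromen-8-yl}(phenyl)methanone
Product: 23 [(3R)-6-geranyl-3,5,7-trihydroxy-2,2-dimethyl-3,4-dihydro-2H-chromen-8-yl](phenyl)methanone (CNP0186586.1)
Conditions: HCl (1.25 M in MeOH), THF, rt
Reagents that add atoms: none
Why: Acid-catalysed methanolysis cleaves the two aryl MOM acetals and the secondary TBS ether in one operation without breaking any bond to C3, so the R configuration is retained; dilute acid at room temperature is chosen to leave the geranyl chain untouched.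

**Compound list**

1 | phloroglucinol | Oc1cc(O)cc(O)c1 | starting material
2 | 3,5-bis(methoxymethoxy)phenol | COCOc1cc(O)cc(OCOC)c1 | intermediate
3 | [3,5-bis(methoxymethoxy)phenoxy]tri(propan-2-yl)silane | COCOc1cc(OCOC)cc(O[Si](C(C)C)(C(C)C)C(C)C)c1 | intermediate
4 | geranyl bromide | CC(C)=CCC/C(C)=C/CBr | starting material
5 | [4-lithio-3,5-bis(methoxymethoxy)phenoxy]tri(propan-2-yl)silane | [Li]c1c(OCOC)cc(O[Si](C(C)C)(C(C)C)C(C)C)cc1OCOC | intermediate
6 | [4-geranyl-3,5-bis(methoxymethoxy)phenoxy]tri(propan-2-yl)silane | CC(C)=CCC/C(C)=C/Cc1c(OCOC)cc(O[Si](C(C)C)(C(C)C)C(C)C)cc1OCOC | intermediate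
7 | 4-geranyl-3,5-bis(methoxymethoxy)phenol | CC(C)=CCC/C(C)=C/Cc1c(OCOC)cc(O)cc1OCOC | intermediate
8 | 2-[(dimethylamino)methyl]-4-geranyl-3,5-bis(methoxymethoxy)phenol | CC(C)=CCC/C(C)=C/Cc1c(OCOC)cc(O)c(CN(C)C)c1OCOC | intermediate
9 | 1-[3-geranyl-6-hydroxy-2,4-bis(methoxymethoxy)phenyl]-N,N,N-trimethylmethanaminium iodide | CC(C)=CCC/C(C)=C/Cc1c(OCOC)cc(O)c(C[N+](C)(C)C)c1OCOC.[I-] | intermediate
10 | 4-geranyl-3,5-bis(methoxymethoxy)-2-{[(4-methylphenyl)sulfonyl]methyl}phenol | CC(C)=CCC/C(C)=C/Cc1c(OCOC)cc(O)c(CS(=O)(=O)c2ccc(C)cc2)c1OCOC | intermediate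
11 | methyl glycolate | COC(=O)CO | starting material
12 | methyl [(tert-butyldimethylsilyl)oxy]acetate | COC(=O)CO[Si](C)(C)C(C)(C)C | intermediate
13 | [(tert-butyldimethylsilyl)oxy]acetic acid | OC(=O)CO[Si](C)(C)C(C)(C)C | intermediate
14 | [(tert-butyldimethylsilyl)oxy]acetic pivalic anhydride | CC(C)(C)C(=O)OC(=O)CO[Si](C)(C)C(C)(C)C | intermediate
15 | 4-geranyl-3,5-bis(methoxymethoxy)-6-methylidenecyclohexa-2,4-dien-1-one | CC(C)=CCC/C(C)=C/CC1=C(OCOC)C(=C)C(=O)C=C1OCOC | intermediate
16 | (3R)-3-[(tert-butyldimethylsilyl)oxy]-6-geranyl-5,7-bis(methoxymethoxy)-3,4-dihydro-2H-chromen-2-one | CC(C)=CCC/C(C)=C/Cc1c(OCOC)cc2OC(=O)[C@H](O[Si](C)(C)C(C)(C)C)Cc2c1OCOC | intermediate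
17 | (3R)-3-[(tert-butyldimethylsilyl)oxy]-4-[3-geranyl-6-hydroxy-2,4-bis(methoxymethoxy)phenyl]butan-2-one (present as its phenoxide) | CC(=O)[C@H](O[Si](C)(C)C(C)(C)C)Cc1c(O)cc(OCOC)c(C/C=C(\C)CCC=C(C)C)c1OCOC | intermediate
18 | 2-{(2R)-2-[(tert-butyldimethylsilyl)oxy]-3-hydroxy-3-methylbutyl}-4-geranyl-3,5-bis(methoxymethoxy)phenol | CC(C)(O)[C@H](O[Si](C)(C)C(C)(C)C)Cc1c(O)cc(OCOC)c(C/C=C(\C)CCC=C(C)C)c1OCOC | intermediate
19 | tert-butyl{[(3R)-6-geranyl-5,7-bis(methoxymethoxy)-2,2-dimethyl-3,4-dihydro-2H-chromen-3-yl]oxy}dimethylsilane | CC(C)=CCC/C(C)=C/Cc1c(OCOC)cc2OC(C)(C)[C@H](O[Si](C)(C)C(C)(C)C)Cc2c1OCOC | intermediate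
20 | N-methoxy-N-methylbenzamide | CON(C)C(=O)c1ccccc1 | starting material
21 | 8-lithio derivative of 19 | CC(C)=CCC/C(C)=C/Cc1c(OCOC)c([Li])c2OC(C)(C)[C@H](O[Si](C)(C)C(C)(C)C)Cc2c1OCOC | intermediate
22 | {(3R)-3-[(tert-butyldimethylsilyl)oxy]-6-geranyl-5,7-bis(methoxymethoxy)-2,2-dimethyl-3,4-dihydro-2H-chromen-8-yl}(phenyl)methanone | CC(C)=CCC/C(C)=C/Cc1c(OCOC)c(C(=O)c3ccccc3)c2OC(C)(C)[C@H](O[Si](C)(C)C(C)(C)C)Cc2c1OCOC | intermediate
23 | [(3R)-6-geranyl-3,5,7-trihydroxy-2,2-dimethyl-3,4-dihydro-2H-chromen-8-yl](phenyl)methanone | CC(C)=CCC/C(C)=C/Cc1c(O)c2c(c(C(=O)c3ccccc3)c1O)OC(C)(C)[C@H](O)C2 | target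

**Step count**

Total: 13 steps. Longest linear sequence: 11 steps (steps 1–6 and 9–13, from phloroglucinol); the acid branch (steps 7–8) joins at step 9.

**Steps most likely to fail**

1. Step 9. The phenoxide of 10 may be O-acylated by the acyl ammonium ion before it loses sulfinate, the methide may be consumed by unreacted phenoxide, or the silyloxy enolate may add with poor or reversed facial selectivity. The fallback leaves the enolate disconnection and uses known chromene chemistry, setting out from 7 and returning at 19.
   - Phenol 7 would be condensed with 3-methylbut-2-enal (ethylenediammonium diacetate, toluene, reflux; condensation then oxa-6π electrocyclisation). Both ortho positions are equivalent, so this gives only 6-geranyl-5,7-bis(methoxymethoxy)-2,2-dimethyl-2H-chromene F1.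
   - Jacobsen–Katsuki epoxidation with the (R,R)-(salen)MnCl complex {chloro[(R,R)-N,N'-bis(3,5-di-tert-butylsalicylidene)cyclohexane-1,2-diaminato]manganese}, NaOCl and 4-phenylpyridine N-oxide should give (3R,4R)-3,4-epoxy-6-geranyl-5,7-bis(methoxymethoxy)-2,2-dimethylchroman F2. This catalyst class reacts with conjugated cis-alkenes well ahead of the isolated trisubstituted alkenes of the geranyl chain.
   - The crude epoxide would be opened by LiAlH4 (THF, 0 °C) at benzylic C4 to (3R)-6-geranyl-5,7-bis(methoxymethoxy)-2,2-dimethylchroman-3-ol F3.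
   - TBSCl and imidazole would convert F3 into 19.

2. Step 11. The hindered tertiary carbinol next to the silyloxy carbon may resist activation, or the oxyphosphonium may eliminate to the isopropenyl compound instead of being displaced. The fallback never opens the lactone, setting out from 16 and returning at 19.
   - Petasis methylenation of 16 (Cp2TiMe2, toluene, 70 °C) would give tert-butyl{[(3R)-6-geranyl-5,7-bis(methoxymethoxy)-2-methylidene-3,4-dihydro-2H-chromen-3-yl]oxy}dimethylsilane F4.
   - Addition of methanol to the enol ether (pyridinium p-toluenesulfonate, MeOH, 0 °C) would give the mixed ketal tert-butyl{[(3R)-6-geranyl-2-methoxy-5,7-bis(methoxymethoxy)-2-methyl-3,4-dihydro-2H-chromen-3-yl]oxy}dimethylsilane F5 as a mixture at C2.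
   - AlMe3 (CH2Cl2, −78 °C → −20 °C) would ionise the tertiary ketal in preference to the formaldehyde acetals and methylate the cyclic oxocarbenium ion, as in C-glycoside synthesis, to give 19.

3. Step 13. Under protic acid a freed C5 or C7 hydroxyl may add to the geranyl 2,3-double bond and close a second pyran ring, while the hindered silyl ether may be slow to leave. The fallback separates the two deprotections and avoids protic acid, setting out from 22 and ending at 23.
   - TBAF (THF, rt) would remove the silyl group to give [(3R)-6-geranyl-3-hydroxy-5,7-bis(methoxymethoxy)-2,2-dimethyl-3,4-dihydro-2H-chromen-8-yl](phenyl)methanone F6.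
   - ZnBr2 and n-PrSH (CH2Cl2, 0 °C) would then cleave the two aryl MOM ethers by thiol capture of the oxocarbenium ion within minutes, giving 23.

Further compounds
F1 | step 9 | 6-geranyl-5,7-bis(methoxymethoxy)-2,2-dimethyl-2H-chromene | CC(C)=CCC/C(C)=C/Cc1c(OCOC)cc2OC(C)(C)C=Cc2c1OCOC
F2 | step 9 | (3R,4R)-3,4-epoxy-6-geranyl-5,7-bis(methoxymethoxy)-2,2-dimethylchroman | CC(C)=CCC/C(C)=C/Cc1c(OCOC)cc2OC(C)(C)[C@@H]3O[C@@H]3c2c1OCOC
F3 | step 9 | (3R)-6-geranyl-5,7-bis(methoxymethoxy)-2,2-dimethylchroman-3-ol | CC(C)=CCC/C(C)=C/Cc1c(OCOC)cc2OC(C)(C)[C@H](O)Cc2c1OCOC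
F4 | step 11 | tert-butyl{[(3R)-6-geranyl-5,7-bis(methoxymethoxy)-2-methylidene-3,4-dihydro-2H-chromen-3-yl]oxy}dimethylsilane | CC(C)=CCC/C(C)=C/Cc1c(OCOC)cc2OC(=C)[C@H](O[Si](C)(C)C(C)(C)C)Cc2c1OCOC
F5 | step 11 | tert-butyl{[(3R)-6-geranyl-2-methoxy-5,7-bis(methoxymethoxy)-2-methyl-3,4-dihydro-2H-chromen-3-yl]oxy}dimethylsilane (both C2 epimers) | CC(C)=CCC/C(C)=C/Cc1c(OCOC)cc2OC(C)(OC)[C@H](O[Si](C)(C)C(C)(C)C)Cc2c1OCOC
F6 | step 13 | [(3R)-6-geranyl-3-hydroxy-5,7-bis(methoxymethoxy)-2,2-dimethyl-3,4-dihydro-2H-chromen-8-yl](phenyl)methanone | CC(C)=CCC/C(C)=C/Cc1c(OCOC)c(C(=O)c3ccccc3)c2OC(C)(C)[C@H](O)Cc2c1OCOC
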